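**Plan**

- Retrosynthesis: the three MOM ethers are cut first, then the C6–geranyl bond (Stille coupling at a C6 iodide) and the C8–prenyl bond (Claisen–Cope shift from a 5-O-prenyl ether), then the O3-benzyl group and the O1–C2 bond of ring C (Mitsunobu).
- The acyclic chain is then cut at C2–C3 and C3–O3 together. C3 is an oxygen-bearing carbon α to the C4 ketone on ring A and C2 is a benzylic carbinol carbon on ring B, so C3, O3 and C2 map onto a ring A diazoketone carbon, an alcohol oxygen and the ring B aldehyde carbon.
- Forward: ring A diazoketone (3 steps) and ring B aldehyde (2 steps) are joined with benzyl alcohol in one three-component step; ring C then closes at O1–C2; the prenyl and geranyl groups are added last.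
- Stereochemistry: C3 (R) is set by a chiral phosphoric acid in the three-component step, which gives the syn adduct. C2 is inverted to R in the Mitsunobu closure, giving the 2,3-trans chromanone. The E geometry of the geranyl group is carried over from geranyl chloride.

Key step: step 6

Remark: the sense of induction of the phosphoric acid in step 6 cannot be predicted with certainty; the acid used is whichever antipode gives the (2R,3S) adduct. Chromanones carry flavanone numbering (O1, C2, C3, C4, C4a, C5–C8, C8a; ring B primed). The acyclic compounds 12 and 13 are named as propan-1-ones, in which the later C3 is C2 and the later C2 is C3.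

**Route**

Step 1
Reactants: 1 2,4,6-trihydroxyacetophenone
Product: 2 1-[2,6-dihydroxy-4-(methoxymethoxy)phenyl]ethan-1-one
Conditions: MOMCl (1.05 equiv), i-Pr2NEt, THF–CH2Cl2, 0 °C
Reagents that add atoms: chloromethyl methyl ether (MOMCl), COCCl
Why: MOM ether formation (O-alkylation of a phenol), in which the 4-hydroxyl, para to the acetyl group and the only one not held in a hydrogen bond to the carbonyl, should react first with one equivalent of MOMCl and leave the symmetric 2,6-diol.

Step 2
Reactants: 2 1-[2,6-dihydroxy-4-(methoxymethoxy)phenyl]ethan-1-one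
Product: 3 1-[2,6-bis(tert-butyldimethylsilyloxy)-4-(methoxymethoxy)phenyl]ethan-1-one
Conditions: TBSCl (3 equiv), imidazole, DMAP (cat.), DMF, 40 °C
Reagents that add atoms: tert-butyldimethylsilyl chloride (TBSCl), CC(C)(C)[Si](C)(C)Cl
Why: Phenol silylation under imidazole/DMAP catalysis should cap both ortho hydroxyls, giving bulky silyl ethers that later keep these ring oxygens away from the carbene and are removable with fluoride in the presence of MOM ethers.

Step 3
Reactants: 3 1-[2,6-bis(tert-butyldimethylsilyloxy)-4-(methoxymethoxy)phenyl]ethan-1-one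
Product: 5 2-diazo-1-[2,6-bis(tert-butyldimethylsilyloxy)-4-(methoxymethoxy)phenyl]ethan-1-one, via trifluoroacetyl diketone 4 (not isolated)
Conditions: LiN(SiMe3)2, THF, −78 °C; CF3CO2CH2CF3; cold aq. HCl; then p-ABSA, Et3N, H2O (1 equiv), MeCN, rt
Reagents that add atoms: 4-acetamidobenzenesulfonyl azide (p-ABSA), CC(=O)Nc1ccc(cc1)S(=O)(=O)N=[N+]=[N-] (the two diazo nitrogens); 2,2,2-trifluoroethyl trifluoroacetate, O=C(OCC(F)(F)F)C(F)(F)F (the trifluoroacetyl group of 4 only, lost again)
Why: Detrifluoroacetylative diazo transfer (Regitz type), in which the kinetic lithium enolate of the methyl ketone is C-trifluoroacetylated and the activated diketone 4 takes up the diazo group from the sulfonyl azide with loss of the trifluoroacetyl group as its sulfonamide, is the standard route to diazomethyl ketones from hindered aryl methyl ketones.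

Step 4
Reactants: 6 5-methoxyresorcinol (5-methoxybenzene-1,3-diol)
Product: 7 1-methoxy-3,5-bis(methoxymethoxy)benzene
Conditions: MOMCl (2.5 equiv), i-Pr2NEt, CH2Cl2, 0 °C to rt
Reagents that add atoms: chloromethyl methyl ether (MOMCl), COCCl
Why: MOM ether formation on both phenols supplies two chelating ortho-directing groups for the next step and acid-labile protection that lasts to the end.

Step 5
Reactants: 7 1-methoxy-3,5-bis(methoxymethoxy)benzene
Product: 9 4-methoxy-2,6-bis(methoxymethoxy)benzaldehyde, via aryllithium 8 (not isolated)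
Conditions: n-BuLi, TMEDA, THF, 0 °C; DMF, 0 °C to rt; H2O
Reagents that add atoms: N,N-dimethylformamide, CN(C)C=O (formyl carbon and oxygen); n-butyllithium, [Li]CCCC (the lithium of 8 only)
Why: Directed ortho-metalation followed by formylation, in which the position between the two MOM ethers is lithiated in preference to the sites next to the methoxy group because two chelating directors act on it, and DMF converts aryllithium 8 into the aldehyde.

Step 6
Reactants: 5 2-diazo-1-[2,6-bis(tert-butyldimethylsilyloxy)-4-(methoxymethoxy)phenyl]ethan-1-one; 10 benzyl alcohol; 9 4-methoxy-2,6-bis(methoxymethoxy)benzaldehyde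
Product: 12 (2R,3S)-2-(benzyloxy)-1-[2,6-bis(tert-butyldimethylsilyloxy)-4-(methoxymethoxy)phenyl]-3-hydroxy-3-[4-methoxy-2,6-bis(methoxymethoxy)phenyl]propan-1-one, via enol of the oxonium ylide 11 (not isolated)
Conditions: Rh2(OAc)4 (2 mol %), TRIP [3,3'-bis(2,4,6-triisopropylphenyl)-1,1'-binaphthyl-2,2'-diyl hydrogen phosphate] (10 mol %, of the handedness that delivers (2R,3S)-12), 4 Å MS, CH2Cl2, −20 °C, 5 (1.5 equiv) added slowly to 9 and 10 (1.5 equiv)
Reagents that add atoms: none
Why: Proposed new method: Rh2(OAc)4 (divalent rhodium) expels nitrogen from 5 to give an electrophilic rhodium carbene at the future C3, benzyl alcohol adds to it, and the oxonium ylide, numbered here as its enol tautomer 11, is intercepted at carbon by aldehyde 9 before the 1,2-proton shift to the plain O–H insertion product can occur, so that C3–O3 and C2–C3 form in one operation. The closest known reaction type is the dirhodium and chiral phosphoric acid co-catalysed three-component coupling of diazo carbonyl compounds with alcohols and imines or electron-poor aldehydes; a doubly ortho-substituted, electron-rich benzaldehyde has not been used in it, and the ortho MOM oxygens are counted on to help the acid hold the formyl group. No ring is closed. Both new stereocentres arise in the C–C bond-forming event and are controlled by the phosphoric acid, which hydrogen-bonds the enol O–H and the aldehyde C=O in a cyclic array, so that the catalyst antipode fixes the R configuration at the benzyloxy carbon and the compact chair-like array favours the syn adduct. The step needs intermolecular attack of the alcohol to outrun trapping of the carbene by the ring A oxygens, which the bulky ortho TBS ethers and the excess of benzyl alcohol should secure, and it needs syn selectivity because the carbinol centre is inverted in step 8.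

Step 7
Reactants: 12 the syn adduct from step 6
Product: 13 (2R,3S)-2-(benzyloxy)-1-[2,6-dihydroxy-4-(methoxymethoxy)phenyl]-3-hydroxy-3-[4-methoxy-2,6-bis(methoxymethoxy)phenyl]propan-1-one
Conditions: TBAF, AcOH (1:1), THF, 0 °C
Reagents that add atoms: none
Why: Fluoride-mediated desilylation cleaves aryl silyl ethers rapidly, the acetic acid buffer should suppress retro-aldol cleavage of the β-hydroxy ketone, and MOM and benzyl ethers are not affected.

Step 8
Reactants: 13 the 2,6-dihydroxyphenyl ketone from step 7
Product: 14 (2R,3R)-3-(benzyloxy)-5-hydroxy-7-(methoxymethoxy)-2-[4-methoxy-2,6-bis(methoxymethoxy)phenyl]chroman-4-one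
Conditions: PPh3, DIAD, THF (0.01 M), 0 °C
Reagents that add atoms: none
Why: Intramolecular Mitsunobu etherification (6-exo-tet), in which the benzylic hydroxyl is activated as its oxyphosphonium ion and displaced with inversion by either of the two equivalent ortho phenols, should turn the syn adduct into the 2,3-trans (2R,3R) chromanone without touching C3.

Step 9
Reactants: 14 the 3-O-benzyl chromanone
Product: 15 (2R,3R)-3,5-dihydroxy-7-(methoxymethoxy)-2-[4-methoxy-2,6-bis(methoxymethoxy)phenyl]chroman-4-one
Conditions: H2 (1 atm), Pd/C (10 %), EtOAc, rt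
Reagents that add atoms: none
Why: Catalytic hydrogenolysis of the benzyl ether is placed here because no alkene is yet present, and the MOM ethers, the chelated aryl ketone and the O1–C2 bond should survive neutral conditions at one atmosphere.

Step 10
Reactants: 15 the 3,5-dihydroxy chromanone
Product: 16 (2R,3R)-3-hydroxy-7-(methoxymethoxy)-2-[4-methoxy-2,6-bis(methoxymethoxy)phenyl]-5-[(3-methylbut-2-en-1-yl)oxy]chroman-4-one
Conditions: 3-methylbut-2-en-1-ol, PPh3, DIAD, THF, 0 °C to rt
Reagents that add atoms: 3-methylbut-2-en-1-ol, CC(C)=CCO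
Why: Mitsunobu etherification alkylates the hydrogen-bonded 5-OH, the only phenol, under neutral conditions, while the hindered secondary 3-OH is neither acidic enough to act as nucleophile nor activated as fast as the primary allylic alcohol.

Step 11
Reactants: 16 the 5-O-prenyl ether
Product: 18 (2R,3R)-3,5-dihydroxy-7-(methoxymethoxy)-2-[4-methoxy-2,6-bis(methoxymethoxy)phenyl]-8-(3-methylbut-2-en-1-yl)chroman-4-one, via C6 dienone 17 (not isolated)
Conditions: Eu(fod)3 [tris(6,6,7,7,8,8,8-heptafluoro-2,2-dimethyloctane-3,5-dionato)europium] (10 mol %), CHCl3, 60 °C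
Reagents that add atoms: none
Why: Claisen–Cope (para-Claisen) rearrangement catalysed by the oxophilic trivalent europium complex, in which a [3,3] shift to C6 gives dienone 17 bearing a 1,1-dimethylallyl group, a second [3,3] shift carries it to C8 as the linear prenyl group and tautomerisation restores the chelated 5-OH, is the established way from 5-O-prenyl flavanones to their 8-prenyl isomers and leaves C2 and C3 untouched.

Step 12
Reactants: 18 the 8-prenyl chromanone
Product: 19 (2R,3R)-3,5-dihydroxy-6-iodo-7-(methoxymethoxy)-2-[4-methoxy-2,6-bis(methoxymethoxy)phenyl]-8-(3-methylbut-2-en-1-yl)chroman-4-one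
Conditions: I2 (1.05 equiv), NaHCO3, THF–H2O, 0 °C
Reagents that add atoms: iodine, II
Why: Electrophilic aromatic iodination through the phenolate, in which C6 is the only free position of ring A and lies ortho to the 5-OH, should be selective because molecular iodine under bicarbonate reacts with the small equilibrium amount of phenolate far faster than with the neutral aryl ethers of ring B or with the trisubstituted alkene.

Step 13
Reactants: 20 geranyl chloride [(2E)-1-chloro-3,7-dimethylocta-2,6-diene]
Product: 21 tributyl[(2E)-3,7-dimethylocta-2,6-dien-1-yl]stannane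
Conditions: Bu3SnH, LiN(i-Pr)2, THF, 0 °C; then 20, −78 °C to rt
Reagents that add atoms: tributyltin hydride, CCCC[SnH](CCCC)CCCC
Why: SN2 alkylation of a stannyl anion, in which Bu3SnLi displaces the primary allylic chloride at the α-carbon, should keep the E double bond in place.

Step 14
Reactants: 19 the C6 iodide; 21 tributyl[(2E)-3,7-dimethylocta-2,6-dien-1-yl]stannane
Product: 22 (2R,3R)-6-[(2E)-3,7-dimethylocta-2,6-dien-1-yl]-3,5-dihydroxy-7-(methoxymethoxy)-2-[4-methoxy-2,6-bis(methoxymethoxy)phenyl]-8-(3-methylbut-2-en-1-yl)chroman-4-one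
Conditions: Pd(PPh3)4 (5 mol %), DMF, 80 °C, degassed
Reagents that add atoms: none
Why: Stille cross-coupling, in which zerovalent palladium inserts into the C6–I bond, the allylstannane transfers the geranyl group and reductive elimination at the less hindered CH2 terminus gives the linear E isomer, runs under neutral conditions that spare the α-ketol and the free phenol.

Step 15
Reactants: 22 the tris-MOM ether
Product: 23 (2R,3R)-2-(2,6-dihydroxy-4-methoxyphenyl)-6-[(2E)-3,7-dimethylocta-2,6-dien-1-yl]-3,5,7-trihydroxy-8-(3-methylbut-2-en-1-yl)chroman-4-one (target)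
Conditions: 3 M aq. HCl, MeOH, 40 °C, stopped at full conversion
Reagents that add atoms: none
Why: Acid-catalysed acetal exchange in methanol removes all three MOM groups as dimethoxymethane, mild temperature and short contact should limit cyclisation of the prenyl and geranyl groups onto neighbouring phenols, and the 2,3-trans arrangement is the thermodynamically preferred one should C2 equilibrate.

**Compound list**

1 | 2,4,6-trihydroxyacetophenone | CC(=O)c1c(O)cc(O)cc1O | starting material
2 | 1-[2,6-dihydroxy-4-(methoxymethoxy)phenyl]ethan-1-one | CC(=O)c1c(O)cc(OCOC)cc1O | intermediate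
3 | 1-[2,6-bis(tert-butyldimethylsilyloxy)-4-(methoxymethoxy)phenyl]ethan-1-one | CC(=O)c1c(O[Si](C)(C)C(C)(C)C)cc(OCOC)cc1O[Si](C)(C)C(C)(C)C | intermediate
4 | 1-[2,6-bis(tert-butyldimethylsilyloxy)-4-(methoxymethoxy)phenyl]-4,4,4-trifluorobutane-1,3-dione | O=C(CC(=O)C(F)(F)F)c1c(O[Si](C)(C)C(C)(C)C)cc(OCOC)cc1O[Si](C)(C)C(C)(C)C | intermediate (not isolated)
5 | 2-diazo-1-[2,6-bis(tert-butyldimethylsilyloxy)-4-(methoxymethoxy)phenyl]ethan-1-one | O=C(C=[N+]=[N-])c1c(O[Si](C)(C)C(C)(C)C)cc(OCOC)cc1O[Si](C)(C)C(C)(C)C | intermediate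
6 | 5-methoxyresorcinol | COc1cc(O)cc(O)c1 | starting material
7 | 1-methoxy-3,5-bis(methoxymethoxy)benzene | COCOc1cc(OC)cc(OCOC)c1 | intermediate
8 | [4-methoxy-2,6-bis(methoxymethoxy)phenyl]lithium | [Li]c1c(OCOC)cc(OC)cc1OCOC | intermediate (not isolated)
9 | 4-methoxy-2,6-bis(methoxymethoxy)benzaldehyde | COc1cc(OCOC)c(C=O)c(OCOC)c1 | intermediate
10 | benzyl alcohol | OCc1ccccc1 | starting material
11 | 2-(benzyloxy)-1-[2,6-bis(tert-butyldimethylsilyloxy)-4-(methoxymethoxy)phenyl]ethen-1-ol (enol tautomer of the oxonium ylide, double-bond geometry not assigned) | OC(=COCc1ccccc1)c1c(O[Si](C)(C)C(C)(C)C)cc(OCOC)cc1O[Si](C)(C)C(C)(C)C | intermediate (not isolated)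
12 | (2R,3S)-2-(benzyloxy)-1-[2,6-bis(tert-butyldimethylsilyloxy)-4-(methoxymethoxy)phenyl]-3-hydroxy-3-[4-methoxy-2,6-bis(methoxymethoxy)phenyl]propan-1-one | COc1cc(OCOC)c([C@H](O)[C@@H](OCc2ccccc2)C(=O)c2c(O[Si](C)(C)C(C)(C)C)cc(OCOC)cc2O[Si](C)(C)C(C)(C)C)c(OCOC)c1 | intermediate
13 | (2R,3S)-2-(benzyloxy)-1-[2,6-dihydroxy-4-(methoxymethoxy)phenyl]-3-hydroxy-3-[4-methoxy-2,6-bis(methoxymethoxy)phenyl]propan-1-one | COc1cc(OCOC)c([C@H](O)[C@@H](OCc2ccccc2)C(=O)c2c(O)cc(OCOC)cc2O)c(OCOC)c1 | intermediate
14 | (2R,3R)-3-(benzyloxy)-5-hydroxy-7-(methoxymethoxy)-2-[4-methoxy-2,6-bis(methoxymethoxy)phenyl]chroman-4-one | COc1cc(OCOC)c([C@H]2Oc3cc(OCOC)cc(O)c3C(=O)[C@@H]2OCc4ccccc4)c(OCOC)c1 | intermediate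
15 | (2R,3R)-3,5-dihydroxy-7-(methoxymethoxy)-2-[4-methoxy-2,6-bis(methoxymethoxy)phenyl]chroman-4-one | COc1cc(OCOC)c([C@H]2Oc3cc(OCOC)cc(O)c3C(=O)[C@@H]2O)c(OCOC)c1 | intermediate
16 | (2R,3R)-3-hydroxy-7-(methoxymethoxy)-2-[4-methoxy-2,6-bis(methoxymethoxy)phenyl]-5-[(3-methylbut-2-en-1-yl)oxy]chroman-4-one | COc1cc(OCOC)c([C@H]2Oc3cc(OCOC)cc(OCC=C(C)C)c3C(=O)[C@@H]2O)c(OCOC)c1 | intermediate
17 | (2R,3R)-3-hydroxy-7-(methoxymethoxy)-2-[4-methoxy-2,6-bis(methoxymethoxy)phenyl]-6-(2-methylbut-3-en-2-yl)-2,3-dihydro-4H-chromene-4,5(6H)-dione (C6 epimers) | COc1cc(OCOC)c([C@H]2OC3=C(C(=O)[C@@H]2O)C(=O)C(C(C)(C)C=C)C(OCOC)=C3)c(OCOC)c1 | intermediate (not isolated)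
18 | (2R,3R)-3,5-dihydroxy-7-(methoxymethoxy)-2-[4-methoxy-2,6-bis(methoxymethoxy)phenyl]-8-(3-methylbut-2-en-1-yl)chroman-4-one | COc1cc(OCOC)c([C@H]2Oc3c(CC=C(C)C)c(OCOC)cc(O)c3C(=O)[C@@H]2O)c(OCOC)c1 | intermediate
19 | (2R,3R)-3,5-dihydroxy-6-iodo-7-(methoxymethoxy)-2-[4-methoxy-2,6-bis(methoxymethoxy)phenyl]-8-(3-methylbut-2-en-1-yl)chroman-4-one | COc1cc(OCOC)c([C@H]2Oc3c(CC=C(C)C)c(OCOC)c(I)c(O)c3C(=O)[C@@H]2O)c(OCOC)c1 | intermediate
20 | geranyl chloride, (2E)-1-chloro-3,7-dimethylocta-2,6-diene | ClC/C=C(\C)CCC=C(C)C | starting material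
21 | tributyl[(2E)-3,7-dimethylocta-2,6-dien-1-yl]stannane | CCCC[Sn](CCCC)(CCCC)C/C=C(\C)CCC=C(C)C | intermediate
22 | (2R,3R)-6-[(2E)-3,7-dimethylocta-2,6-dien-1-yl]-3,5-dihydroxy-7-(methoxymethoxy)-2-[4-methoxy-2,6-bis(methoxymethoxy)phenyl]-8-(3-methylbut-2-en-1-yl)chroman-4-one | COc1cc(OCOC)c([C@H]2Oc3c(CC=C(C)C)c(OCOC)c(C/C=C(\C)CCC=C(C)C)c(O)c3C(=O)[C@@H]2O)c(OCOC)c1 | intermediate
23 | (2R,3R)-2-(2,6-dihydroxy-4-methoxyphenyl)-6-[(2E)-3,7-dimethylocta-2,6-dien-1-yl]-3,5,7-trihydroxy-8-(3-methylbut-2-en-1-yl)chroman-4-one | COc1cc(O)c([C@H]2Oc3c(CC=C(C)C)c(O)c(C/C=C(\C)CCC=C(C)C)c(O)c3C(=O)[C@@H]2O)c(O)c1 | target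

**Step count**

Total: 15 steps. Longest linear sequence: 12 steps (steps 1–3, 6–12, 14 and 15).

**Steps most likely to fail**

Step 6. The 1,2-proton shift of the ylide may outrun its addition to the hindered, electron-rich formyl group, or the addition may proceed with poor facial control. The fallback makes the two bonds one after the other by known chemistry. Setting out from 5 and 10, Rh2(OAc)4-catalysed O–H insertion without the aldehyde would give 2-(benzyloxy)-1-[2,6-bis(tert-butyldimethylsilyloxy)-4-(methoxymethoxy)phenyl]ethan-1-one F1. Its Z-enol borinate, formed with diisopinocampheylboron triflate and i-Pr2NEt in CH2Cl2 at −78 °C, would add to aldehyde 9 through a closed chair transition state to give the syn aldol. The antipode of the boron reagent is chosen to deliver the (2R,3S) adduct, and the route is rejoined at 12.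

Step 12. The iodinating agent may attack the prenyl double bond or the electron-rich ring B in place of C6. The fallback halogenates before any alkene is present and reverses the order in which the two side chains arrive.
- Setting out from 15, benzyltrimethylammonium dichloroiodate with CaCO3 in CH2Cl2–MeOH, a reagent that iodinates free phenols ortho to a chelated hydroxyl and leaves aryl ethers alone without added Lewis acid, would give (2R,3R)-3,5-dihydroxy-6-iodo-7-(methoxymethoxy)-2-[4-methoxy-2,6-bis(methoxymethoxy)phenyl]chroman-4-one F2.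
- Stille coupling of F2 with 21 [Pd(PPh3)4, zerovalent palladium, DMF] would give (2R,3R)-6-[(2E)-3,7-dimethylocta-2,6-dien-1-yl]-3,5-dihydroxy-7-(methoxymethoxy)-2-[4-methoxy-2,6-bis(methoxymethoxy)phenyl]chroman-4-one F3.
- Mitsunobu etherification with 3-methylbut-2-en-1-ol would give (2R,3R)-6-[(2E)-3,7-dimethylocta-2,6-dien-1-yl]-3-hydroxy-7-(methoxymethoxy)-2-[4-methoxy-2,6-bis(methoxymethoxy)phenyl]-5-[(3-methylbut-2-en-1-yl)oxy]chroman-4-one F4.
- Eu(fod)3-catalysed para-Claisen rearrangement of F4 would place the prenyl group at C8, because in the ortho dienone only the 1,1-dimethylallyl group can migrate on through an unsubstituted vinyl terminus. The route is rejoined at 22.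

Step 8. The activated benzylic oxygen, flanked by three oxygen donors on ring B, may ionise or be lost by elimination to the α-benzyloxy enone, so that the displacement is no longer a clean inversion. The fallback uses that ionisation on purpose. Setting out from 13, catalytic camphorsulfonic acid in CH2Cl2 at 0 °C would generate the stabilised benzylic cation, which the ortho phenol closes under thermodynamic control to the 2,3-trans chromanone with both large groups equatorial. Either C2 epimer of the adduct would then converge, only the C3 configuration from step 6 has to be carried, and the route is rejoined at 14. No new compound arises on this path (entry F0).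

**Further compounds**

F1 | step 6 | 2-(benzyloxy)-1-[2,6-bis(tert-butyldimethylsilyloxy)-4-(methoxymethoxy)phenyl]ethan-1-one | O=C(COCc1ccccc1)c1c(O[Si](C)(C)C(C)(C)C)cc(OCOC)cc1O[Si](C)(C)C(C)(C)C
F0 | step 8 | none | none
F2 | step 12 | (2R,3R)-3,5-dihydroxy-6-iodo-7-(methoxymethoxy)-2-[4-methoxy-2,6-bis(methoxymethoxy)phenyl]chroman-4-one | COc1cc(OCOC)c([C@H]2Oc3cc(OCOC)c(I)c(O)c3C(=O)[C@@H]2O)c(OCOC)c1
F3 | step 12 | (2R,3R)-6-[(2E)-3,7-dimethylocta-2,6-dien-1-yl]-3,5-dihydroxy-7-(methoxymethoxy)-2-[4-methoxy-2,6-bis(methoxymethoxy)phenyl]chroman-4-one | COc1cc(OCOC)c([C@H]2Oc3cc(OCOC)c(C/C=C(\C)CCC=C(C)C)c(O)c3C(=O)[C@@H]2O)c(OCOC)c1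
F4 | step 12 | (2R,3R)-6-[(2E)-3,7-dimethylocta-2,6-dien-1-yl]-3-hydroxy-7-(methoxymethoxy)-2-[4-methoxy-2,6-bis(methoxymethoxy)phenyl]-5-[(3-methylbut-2-en-1-yl)oxy]chroman-4-one | COc1cc(OCOC)c([C@H]2Oc3cc(OCOC)c(C/C=C(\C)CCC=C(C)C)c(OCC=C(C)C)c3C(=O)[C@@H]2O)c(OCOC)c1
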